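1. Start from what cannot happen: a flask cannot draw more reagent than it was charged with. Hold every yield against that ceiling.

| flask | substrate | reagent | remark | time |
|---|---|---|---|---|
| south-west | 16 mM | 22 mM | run made earlier |  |
| west | 41 mM | 22 mM | run made earlier |  |
| alder | 20 mM | 22.0 mM |  | 30 min |
| oak | 30 mM | 22.0 mM |  | 30 min |
| birch | 50 mM | 22.0 mM |  | 30 min |

| run | time / min | target / % | substrate / % |
|---|---|---|---|
| south-west | 2.50 | 1.3 | 100.3 |
| south-west | 6.00 | 1.9 | 97.6 |
| south-west | 12.0 | 5.5 | 92.8 |
| south-west | 30.0 | 16.4 | 66.7 |
| west | 2.50 | 0.7 | 99.7 |
| west | 6.00 | 3.3 | 95.4 |
| west | 12.0 | 7.0 | 84.0 |
| west | 30.0 | 17.3 | 42.3 |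

(readings scatter by 1 percentage point)

1. [target] at the end for alder, oak, birch, in this order
2. how the row runs (falls all the way / rises all the way / falls, then rises / hardly changes / rises, then falls)

- a species is counted by the substrate in it: one side product counts as two
- steps under discussion: substrate + reagent + target -> 2 target; substrate + reagent -> target; substrate + target -> side product
- "hardly changes" means that all values lie within two and a half points (for a concentration: within two and a half percent of the largest)

2. Count the reagent. Each target costs one reagent. Each side product also costs one, but counts as two, so it costs half a reagent per substrate counted in it. Define the draw as the reagent spent per substrate charged: target plus half the side product, the side product being whatever substrate and target no longer account for. At the last reading the west run has a draw of 37.5%. With its charges, that leaves 30.1% of its reagent.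

3. Try the bench rule: at the same time and the same reagent charge, expect the same percent yield. The south-west and west runs read 16.4% and 17.3% at their last reading, a gap of 0.9 percentage points against a scatter of 1 point. Take 16.8% of the charge. This gives 3.37 mM for alder, 5.05 mM for oak and 8.43 mM for birch, a row that keeps rising.

4. Find the border with the ratio of substrate to reagent charged. The west run was charged at 1.86. Oak, at 1.36, lies inside that, but birch, at 2.27, lies beyond it.

5. Apply the west draw to both. By this estimate, at 30 min oak keeps 48.9% of its reagent and birch 14.8%. My own reckoning stands by the rule for alder and oak. Birch keeps less of its reagent than oak and lies beyond both runs, so for birch I expect less than the rule's figure, without saying how much less.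

6. The forecast commits further: 4 mM, 6.3 mM and 5.8 mM, a row that rises, then falls. Its ground is that “reagent must stay above about 8 mM”. My own estimate from the west draw leaves birch 3.25 mM of reagent.

7. The flasks give 3.67 mM, 5.77 mM and 5.46 mM, a row that rises, then falls.

    substrate + reagent + target → 2 target (k = 6.00 /M²/s)
    substrate + reagent → target (k = 0.00170 /M/s)
    substrate + target → side product (k = 0.0500 /M/s)

At the end of alder, with each step taken net, target is still being made 2.10 times as fast as it is used up. Alder's draw comes to 28.8%, which leaves 73.8% of its reagent. Birch's draw comes to 34.3%, which leaves 22.0% of its reagent.

(The runs come from a simulation on assumed constants, noise included.)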